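## Structural features

The target is a flavan: a chromane in which ring A (benzene) is fused through C4a and C8a to ring C (a dihydropyran made of O1, C2, C3 and C4), with a 3,4,5-trimethoxyphenyl group (ring B) on C2. Ring A carries methoxy groups on C7 and C8, so C8a, the carbon that holds O1, sits between an oxygenated carbon and the ring fusion, and ring B is symmetrical. The only stereocentre is C2 (S); it has no stereogenic neighbour, because C3 and C4 are plain methylene groups, so the task is absolute control with nothing in the molecule to relay it. The C2–O1 bond is both a benzylic ether (towards ring B) and an aryl ether (towards ring A); it is the fragile point, open to acid ionisation (ring opening, loss of configuration) and to hydrogenolysis, and the five aryl methyl ethers exclude strong Lewis acids. Neither C3 nor C4 keeps a functional group, so any handle used to build ring C has to be erased without disturbing C2. The real difficulty is therefore to create an isolated benzylic ether stereocentre enantioselectively and to keep it while the leftover functionality is removed. The key step uses the fact that C4 is a single carbon between C4a of ring A and the C3–C2–ring B unit: it can be carbon monoxide inserted between the iodine-bearing carbon of an ortho-iodophenol and a terminal arylacetylene whose two sp carbons become C3 and C2, the phenol oxygen becoming O1. The 7,8-dioxygenation helps, since in the phenol that supplies ring A the carbon that must become C4a is the only free one ortho to the hydroxyl group.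

## Logic of the disconnections

14 to 13. The C4–H bond is exchanged for a C4–O bond. This is the one C–O bond that leaves easily, because a cation at C4 is benzylic to ring A, para (through C4a) to the C7 methoxy group and ortho to O1. The gain is that 13 is the direct product of a double hydrogenation. The forward step must ionise C4–O and not C2–O1 and must leave C2 untouched; no control is needed at C4, since that centre disappears.

13 to 11. The C2–H, C3–H, C4–H and O–H bonds introduced by two molecules of hydrogen are removed. This erases both stereocentres and gives a flat, achiral, robust chromen-4-one of a class that is documented in enantioselective hydrogenation. The gain is that all stereochemistry is reduced to one catalyst-controlled operation on a late compound. The forward step must select one face at C2 and reduce only the pyranone ring, with no arene saturation and no C2–O1 hydrogenolysis.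

11 to 5, 7 and 8. The bonds C4a–C4, C4–C3 and O1–C2 are cut. C4 is a lone carbon between the two aromatic halves and can be 8. Ring C disappears and the skeleton divides into two aromatic pieces of similar size that already carry all five methoxy groups, plus a one-carbon gas, so the route is convergent. The forward step requires that CO insertion precede alkyne coupling, that six-membered closure beat five-membered closure, and that 5 carry its iodine at exactly the ortho position.

5 to 2. The C–I bond ortho to the hydroxyl group is cut, and the O–H bond is masked. Electrophilic iodination of 1 would be divided between the positions ortho and para to the hydroxyl group, each also activated by a methoxy group, so the iodine is placed by directed metalation. This needs a group on the phenol oxygen that outranks methoxy as a director, survives an alkyllithium base and leaves under mild acid. An acetal made from an enol ether serves, which avoids the carcinogenic chloromethyl alkyl ether of the more usual acetal, and its removal is run in the same operation as the iodination.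

2 to 1. The O–C(acetal) bond is cut, returning the commercial phenol. The forward step is an acid-catalysed addition with no by-product.

7 to 6. The bond between the ring-bound alkyne carbon and the terminal alkyne carbon is cut, which is a one-carbon homologation of an aldehyde. 6 is a cheap bulk chemical and is non-enolisable, so a base-mediated homologation at room temperature is sufficient.

## Other disconnections considered

Alternative 1: The cut is the C2=C3 bond of the flav-2-ene A1 (7,8-dimethoxy-2-(3,4,5-trimethoxyphenyl)-4H-chromene), reached from 14 by removing the C2–H and C3–H bonds. In the forward sense the phosphonium salt A2 has the ring A phenol oxygen acylated by the ring B acid and a CH2CH2PPh3 arm on C4a. Deprotonation at C3 gives the ylide, which attacks the ester carbonyl; an intramolecular Wittig reaction closes ring C as the enol ether A1, and a chiral complex of the type [Ir(cod)(P,N-ligand)]BArF would hydrogenate A1 to 14.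
- In its favour: the stereocentre is set in the last step, no oxygen is left at C4, so no acid is needed once C2 exists, and no carbon monoxide is handled. On these three points it is better than the chosen plan. Its reliance on catalyst-controlled hydrogenation of a C2=C3 bond is equal.
- Against it here: A2 needs a two-carbon arm built ortho to the phenol of ring A, which costs several linear steps. A non-stabilised ylide has to add to an aryl ester whose phenoxide is a good leaving group, so acyl transfer to carbon can compete with olefination. A1 is an acid-sensitive enol ether that can hydrolyse or isomerise into conjugation with ring A. A stoichiometric amount of Ph3PO is formed.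
- Comparison: it forms one ring bond by stoichiometric phosphorus chemistry where the chosen step forms three catalytically, and it would be about two to three steps longer, while its end-game is shorter and gentler.

Alternative 2: The cuts are C8a–O1 and the C8–O bond. The alcohol A4, (S)-3-(2-fluoro-4-methoxyphenyl)-1-(3,4,5-trimethoxyphenyl)propan-1-ol, carries fluorine at the future C8a and a hydrogen at the future C8, between fluorine and the C7 methoxy group. It is converted into its alkoxide with n-BuLi, lithiated at C8 with s-BuLi, and loses LiF. The alkoxide adds to the aryne at C8a, and the aryllithium regenerated at C8 is trapped with B(OMe)3 and oxidised with H2O2 to A3, (S)-7-methoxy-2-(3,4,5-trimethoxyphenyl)chroman-8-ol. O-Methylation would then give 14.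
- In its favour: C2 is set beforehand by a standard asymmetric ketone reduction and no bond to it is made or broken afterwards, which is better than the chosen plan for stereochemical security. No pressurised or toxic gas is needed, which is better on hazard. The aryne both closes ring C and returns the carbanion exactly where the C8 oxygen is required, so the C8 substituent is used and not merely carried. The step count is about equal.
- Against it here: two pyrophoric alkyllithium reagents are used in sequence at low temperature with exact stoichiometry, since excess base adds to the aryne. The borylation and oxidation take place at a carbon flanked by two oxygens. A toxic methylating agent is needed at the end, and the fluorinated ring A building block is less common.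
- Comparison: mechanistically it is stoichiometric anionic chemistry against a catalytic three-component assembly. It is equally convergent.

Alternative 3: The cuts are O1–C2 and C3–C4, with an extra formyl carbon on C3 that is removed later. 2-Hydroxy-3,4-dimethoxybenzaldehyde A6 and (E)-3,4,5-trimethoxycinnamaldehyde A7 react under a diarylprolinol trimethylsilyl ether and a carboxylic acid. Iminium activation of A7 is followed by oxa-Michael addition of the phenol at the future C2, enamine aldol onto the aldehyde of A6 and dehydration, giving A5, (R)-7,8-dimethoxy-2-(3,4,5-trimethoxyphenyl)-2H-chromene-3-carbaldehyde. Decarbonylation and saturation of C3=C4 would follow.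
- In its favour: it is the shortest plan (three to four steps from commercial aldehydes), the ring is built at room temperature without metal or carbon monoxide, and the stereocentre arises in the ring-forming step. On step count and on hazard it is better than the chosen plan.
- Against it here: the iminium ion of the electron-rich A7 is a weak acceptor. The phenol of A6 is hindered by its ortho methoxy group and hydrogen-bonded to its aldehyde. The oxa-Michael step is reversible, which can erode the enantiomeric purity. C2 of A5 is an allylic and benzylic ether in a 2H-chromene that can open electrocyclically to an ortho-quinone methide, so a hot decarbonylation with RhCl(PPh3)3 threatens the configuration. The later hydrogenation has to spare the allylic, benzylic C2–O1 bond.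
- Comparison: the chosen plan creates C2 after ring construction on a robust flat substrate and exposes it to one mild step; this alternative creates C2 first and then passes it through two steps that endanger it. Both plans discard a group (CHO there, OH here), which is equal.

Key step: step 4

Assumption: SINpEt·HBF4 is 1,3-bis[(R)-1-(naphthalen-1-yl)ethyl]-4,5-dihydro-1H-imidazol-3-ium tetrafluoroborate. Its (R,R) antipode is written as the one that leads to 2S. The sense of induction is to be confirmed on the first run, and the equally accessible (S,S) salt replaces it if the sense is opposite.

Remark: 7 is also a catalogue compound; buying it would remove step 3. It is made here in one step from the cheap aldehyde so that the plan does not depend on supply.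

## Route

Step 1
Reactants: 1 2,3-dimethoxyphenol
Product: 2 2-(2,3-dimethoxyphenoxy)tetrahydro-2H-pyran (racemic acetal)
Conditions: 3,4-dihydro-2H-pyran (1.5 equiv), PPTS (5 mol %), CH2Cl2, rt
Reagents that add atoms: 3,4-dihydro-2H-pyran, C1=COCCC1
Why: Acid-catalysed addition of the phenol O–H across the enol ether (tetrahydropyranylation). The acetal masks the acidic proton and supplies a chelating directing group for step 2 without use of a chloromethyl ether.

Step 2
Reactants: 2 2-(2,3-dimethoxyphenoxy)tetrahydro-2H-pyran
Product: 5 6-iodo-2,3-dimethoxyphenol, via aryllithium 3 (not isolated), via iodo THP ether 4 (not isolated)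
Conditions: n-BuLi (1.2 equiv), THF, 0 °C to rt; I2 (1.3 equiv), THF, −78 °C to rt; aq. Na2S2O3 work-up; crude 4, TsOH·H2O (5 mol %), MeOH, rt
Reagents that add atoms: iodine, [I][I]
Why: Directed ortho-metalation: the two acetal oxygens chelate lithium and direct deprotonation to the only position ortho to the aryloxy group, in preference to the position next to the single methoxy director. Iodinolysis of the aryllithium and acid-catalysed transacetalisation in methanol then release the phenol.

Step 3
Reactants: 6 3,4,5-trimethoxybenzaldehyde
Product: 7 5-ethynyl-1,2,3-trimethoxybenzene
Conditions: dimethyl (1-diazo-2-oxopropyl)phosphonate (1.2 equiv, commercial MeCN solution), K2CO3 (2 equiv), MeOH, 0 °C to rt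
Reagents that add atoms: dimethyl (1-diazo-2-oxopropyl)phosphonate, CC(=O)C(=[N+]=[N-])P(=O)(OC)OC
Why: Seyferth–Gilbert homologation in the Ohira–Bestmann variant: methanolysis of the acetyl group gives the diazomethylphosphonate anion, olefination of the aldehyde gives a diazoalkene, and loss of N2 with 1,2-hydrogen shift gives the terminal alkyne. The aldehyde is non-enolisable, and the reagent is handled only as a dilute solution at room temperature.

Step 4
Reactants: 5 6-iodo-2,3-dimethoxyphenol; 7 5-ethynyl-1,2,3-trimethoxybenzene; 8 carbon monoxide
Product: 11 7,8-dimethoxy-2-(3,4,5-trimethoxyphenyl)-4H-chromen-4-one, via aryl ynone 9 (not isolated), via enaminone 10 (not isolated)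
Conditions: PdCl2(PPh3)2 (5 mol %), CO (1 atm, balloon), Et2NH (degassed, solvent), 50 °C, 7 added over 2 h
Reagents that add atoms: none
Why: Zerovalent palladium, formed in the flask from PdCl2(PPh3)2, adds oxidatively to the C–I bond of 5 at the future C4a, and 8 inserts to give an aroylpalladium iodide. Diethylamine deprotonates the coordinated alkyne 7, and reductive elimination from the aroyl(alkynyl)palladium species gives ynone 9, which creates C4a–C4 and C4–C3. Diethylamine then adds in conjugate fashion to 9 to give enaminone 10, and the phenol oxygen attacks the amine-bearing carbon (future C2) with loss of diethylamine, so that ring C closes by a 6-endo-trig addition–elimination. The closest known reaction type is the palladium-catalysed carbonylative annulation of ortho-iodophenols with terminal arylacetylenes in a secondary amine, of which this is a direct application. No stereocentre is formed; 11 is planar and achiral. Three selectivities are needed: the position of ring fusion is fixed by the iodine of 5, which occupies the only carbon ortho to the hydroxyl group; carbonylative coupling must outrun direct aryl–alkyne coupling, which the electron-rich aryl group (fast migration to CO), the absence of copper, a CO-saturated solution and slow addition of 7 favour; and six-membered closure must outrun 5-exo-dig closure to the aurone, which conversion of the ynone into 10 secures because its α-carbon is no longer electrophilic. Atmospheric CO pressure is chosen to keep the inventory of toxic gas small.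

Step 5
Reactants: 11 7,8-dimethoxy-2-(3,4,5-trimethoxyphenyl)-4H-chromen-4-one
Product: 13 (2S,4S)-7,8-dimethoxy-2-(3,4,5-trimethoxyphenyl)chroman-4-ol, via flavanone 12 (not isolated)
Conditions: Ru(cod)(2-methylallyl)2 (5 mol %), (R,R)-SINpEt·HBF4 (10 mol %), KOt-Bu (15 mol %), n-hexane, 70 °C; then 11, H2 (100 bar), toluene/n-hexane, 25 °C
Reagents that add atoms: none
Why: Asymmetric hydrogenation of a flavone by a chiral bis(N-heterocyclic carbene) ruthenium catalyst, a documented reaction of this substrate class: hydrogen is added to one enantiotopic face of C2=C3, so C2 is set by the catalyst alone (S with the ligand antipode chosen). The carbonyl of flavanone 12 should then be reduced on the same face, placing the C4 hydroxyl cis to the C2 aryl group; this C4 configuration is immaterial because step 6 removes it. The benzene rings and the C2–O1 bond should survive, because this catalyst type reduces the pyranone ring selectively.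

Step 6
Reactants: 13 (2S,4S)-7,8-dimethoxy-2-(3,4,5-trimethoxyphenyl)chroman-4-ol
Product: 14 (2S)-7,8-dimethoxy-2-(3,4,5-trimethoxyphenyl)chromane [(2S)-7,8,3',4',5'-pentamethoxyflavan]
Conditions: Et3SiH (3 equiv), CF3CO2H (5 equiv, added last), CH2Cl2, −40 to 0 °C
Reagents that add atoms: none
Why: Ionic hydrogenation (reductive deoxygenation of a benzylic alcohol): the acid ionises C4–OH to a cation stabilised by O1 (ortho) and by the C7 methoxy group (para to C4a), and the silane delivers hydride to it. C2 takes no part; ionisation of C2–O1 would need protonation of a weakly basic aryl ether oxygen and is held back by low temperature, excess silane and short contact, so the S configuration should pass unchanged.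

## Compound list

1 | 2,3-dimethoxyphenol | COc1cccc(O)c1OC | starting material
2 | 2-(2,3-dimethoxyphenoxy)tetrahydro-2H-pyran (racemic) | COc1cccc(OC2CCCCO2)c1OC | intermediate
3 | [3,4-dimethoxy-2-(tetrahydro-2H-pyran-2-yloxy)phenyl]lithium | COc1ccc([Li])c(OC2CCCCO2)c1OC | intermediate (not isolated)
4 | 2-(6-iodo-2,3-dimethoxyphenoxy)tetrahydro-2H-pyran (racemic) | COc1ccc(I)c(OC2CCCCO2)c1OC | intermediate (not isolated)
5 | 6-iodo-2,3-dimethoxyphenol | COc1ccc(I)c(O)c1OC | intermediate
6 | 3,4,5-trimethoxybenzaldehyde | COc1cc(C=O)cc(OC)c1OC | starting material
7 | 5-ethynyl-1,2,3-trimethoxybenzene | COc1cc(C#C)cc(OC)c1OC | intermediate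
8 | carbon monoxide | [C-]#[O+] | starting material
9 | 1-(2-hydroxy-3,4-dimethoxyphenyl)-3-(3,4,5-trimethoxyphenyl)prop-2-yn-1-one | COc1cc(C#CC(=O)c2ccc(OC)c(OC)c2O)cc(OC)c1OC | intermediate (not isolated)
10 | (E)-3-(diethylamino)-1-(2-hydroxy-3,4-dimethoxyphenyl)-3-(3,4,5-trimethoxyphenyl)prop-2-en-1-one | CCN(CC)/C(=C/C(=O)c1ccc(OC)c(OC)c1O)c1cc(OC)c(OC)c(OC)c1 | intermediate (not isolated)
11 | 7,8-dimethoxy-2-(3,4,5-trimethoxyphenyl)-4H-chromen-4-one | COc1cc(-c2cc(=O)c3ccc(OC)c(OC)c3o2)cc(OC)c1OC | intermediate
12 | (2S)-7,8-dimethoxy-2-(3,4,5-trimethoxyphenyl)chroman-4-one | COc1cc([C@@H]2CC(=O)c3ccc(OC)c(OC)c3O2)cc(OC)c1OC | intermediate (not isolated)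
13 | (2S,4S)-7,8-dimethoxy-2-(3,4,5-trimethoxyphenyl)chroman-4-ol (2,4-cis) | COc1cc([C@@H]2C[C@H](O)c3ccc(OC)c(OC)c3O2)cc(OC)c1OC | intermediate
14 | (2S)-7,8-dimethoxy-2-(3,4,5-trimethoxyphenyl)chromane, (2S)-7,8,3',4',5'-pentamethoxyflavan | COc1cc([C@@H]2CCc3ccc(OC)c(OC)c3O2)cc(OC)c1OC | target

## Step count and least certain steps

Total step count: 6. Longest linear sequence: 5 (steps 1, 2, 4, 5 and 6); step 3 is a one-step side branch.

Step 4 (key step). The likely failures are direct, carbonyl-free coupling of the arylpalladium intermediate with the alkyne followed by five-membered ring closure, five-membered closure of the ynone before the amine has added, and sluggish oxidative addition to the electron-rich, ortho-oxygenated aryl iodide with alkyne homocoupling taking over. The fallback drops the carbonylation and builds the same flavone by condensation and oxidative cyclisation. It sets out from 6: Claisen–Schmidt condensation of 6 with purchased 1-(2-hydroxy-3,4-dimethoxyphenyl)ethanone F1 (KOH, EtOH, rt) should give (E)-1-(2-hydroxy-3,4-dimethoxyphenyl)-3-(3,4,5-trimethoxyphenyl)prop-2-en-1-one F2. Oxidative cyclisation of F2 with catalytic I2 in DMSO at about 120 °C should close ring C with dehydrogenation, and the route is rejoined at 11.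

Step 5. The likely failures are poor facial discrimination at C2 or stalling before full reduction, because the oxygen substituent next to O1 and the bulky tri-oxygenated ring B lie at the edge of the documented substrate range; base-induced reversible ring opening of the flavanone stage and partial arene saturation at high pressure are further concerns. The fallback sets the stereocentre by asymmetric ketone reduction on an open chain and closes ring C with inversion. It sets out from 6 and 5:
- Addition of CH2=CHMgBr to 6 (THF, 0 °C) should give racemic 1-(3,4,5-trimethoxyphenyl)prop-2-en-1-ol F3.
- Heck arylation of F3 with 5 (Pd(OAc)2, Bu4NCl, NaHCO3, DMF, 60 °C) should give, after enol–ketone tautomerisation, 3-(2-hydroxy-3,4-dimethoxyphenyl)-1-(3,4,5-trimethoxyphenyl)propan-1-one F4.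
- Asymmetric transfer hydrogenation of F4 with RuCl(p-cymene)[(R,R)-TsDPEN] in HCO2H/Et3N should give (R)-6-[3-hydroxy-3-(3,4,5-trimethoxyphenyl)propyl]-2,3-dimethoxyphenol F5.
- Mitsunobu cyclisation of F5 (PPh3, DIAD, THF, 0 °C) should form O1–C2 with inversion, so the route is rejoined at 14, bypassing 11 and 13.

Step 6. The likely failures are ionisation at C2–O1 in competition with C4 (loss of configuration, reductive ring opening) and capture of the C4 cation by an electron-rich ring of a second molecule before hydride transfer. The fallback replaces the cation by a radical. It sets out from 13: acylation with 1,1'-thiocarbonyldiimidazole (DMAP cat., CH2Cl2, rt) should give O-[(2S,4S)-7,8-dimethoxy-2-(3,4,5-trimethoxyphenyl)chroman-4-yl] 1H-imidazole-1-carbothioate F6. Barton–McCombie reduction of F6 with (Me3Si)3SiH and AIBN in toluene at 80 °C should replace the C4 oxygen by hydrogen under neutral conditions, and the route is rejoined at 14.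

Step 2. The likely failures are incomplete or misdirected metalation (competing deprotonation next to the C3 methoxy group), since the acetal is a weaker director than a carbamate, and premature loss of the acetal. The fallback uses the strongest oxygen-based director and a hydrolytic release. It sets out from 1: carbamoylation with ClC(O)NEt2 (K2CO3, MeCN, reflux) should give 2,3-dimethoxyphenyl N,N-diethylcarbamate F7. Metalation with s-BuLi/TMEDA in THF at −78 °C and an I2 quench at that temperature (to forestall anionic Fries rearrangement) should give 6-iodo-2,3-dimethoxyphenyl N,N-diethylcarbamate F8. Hydrolysis of F8 with NaOH in aqueous EtOH at reflux rejoins the route at 5.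

## Further compounds

F1 | step 4 | 1-(2-hydroxy-3,4-dimethoxyphenyl)ethanone (purchased) | CC(=O)c1ccc(OC)c(OC)c1O
F2 | step 4 | (E)-1-(2-hydroxy-3,4-dimethoxyphenyl)-3-(3,4,5-trimethoxyphenyl)prop-2-en-1-one | COc1cc(/C=C/C(=O)c2ccc(OC)c(OC)c2O)cc(OC)c1OC
F3 | step 5 | 1-(3,4,5-trimethoxyphenyl)prop-2-en-1-ol (racemic) | COc1cc(C(O)C=C)cc(OC)c1OC
F4 | step 5 | 3-(2-hydroxy-3,4-dimethoxyphenyl)-1-(3,4,5-trimethoxyphenyl)propan-1-one | COc1cc(C(=O)CCc2ccc(OC)c(OC)c2O)cc(OC)c1OC
F5 | step 5 | (R)-6-[3-hydroxy-3-(3,4,5-trimethoxyphenyl)propyl]-2,3-dimethoxyphenol | COc1cc([C@H](O)CCc2ccc(OC)c(OC)c2O)cc(OC)c1OC
F6 | step 6 | O-[(2S,4S)-7,8-dimethoxy-2-(3,4,5-trimethoxyphenyl)chroman-4-yl] 1H-imidazole-1-carbothioate | COc1cc([C@@H]2C[C@H](OC(=S)n3ccnc3)c3ccc(OC)c(OC)c3O2)cc(OC)c1OC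
F7 | step 2 | 2,3-dimethoxyphenyl N,N-diethylcarbamate | CCN(CC)C(=O)Oc1cccc(OC)c1OC
F8 | step 2 | 6-iodo-2,3-dimethoxyphenyl N,N-diethylcarbamate | CCN(CC)C(=O)Oc1c(I)ccc(OC)c1OC
A1 | alternative 1 | 7,8-dimethoxy-2-(3,4,5-trimethoxyphenyl)-4H-chromene | COc1cc(C2=CCc3ccc(OC)c(OC)c3O2)cc(OC)c1OC
A2 | alternative 1 | {2-[3,4-dimethoxy-2-(3,4,5-trimethoxybenzoyloxy)phenyl]ethyl}triphenylphosphonium bromide | COc1cc(C(=O)Oc2c(CC[P+](c3ccccc3)(c3ccccc3)c3ccccc3)ccc(OC)c2OC)cc(OC)c1OC.[Br-]
A3 | alternative 2 | (S)-7-methoxy-2-(3,4,5-trimethoxyphenyl)chroman-8-ol | COc1cc([C@@H]2CCc3ccc(OC)c(O)c3O2)cc(OC)c1OC
A4 | alternative 2 | (S)-3-(2-fluoro-4-methoxyphenyl)-1-(3,4,5-trimethoxyphenyl)propan-1-ol | COc1cc([C@H](CCc2ccc(OC)cc2F)O)cc(OC)c1OC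
A5 | alternative 3 | (R)-7,8-dimethoxy-2-(3,4,5-trimethoxyphenyl)-2H-chromene-3-carbaldehyde | COc1cc([C@@H]2C(C=O)=Cc3ccc(OC)c(OC)c3O2)cc(OC)c1OC
A6 | alternative 3 | 2-hydroxy-3,4-dimethoxybenzaldehyde | COc1ccc(C=O)c(O)c1OC
A7 | alternative 3 | (E)-3-(3,4,5-trimethoxyphenyl)prop-2-enal | COc1cc(/C=C/C=O)cc(OC)c1OC
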